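1. Electrophile was left over when both earlier runs ended: 63.9 % of the charge in ochre and 58.6 % in blue, although blue held 38 mM of electrophile and 38 mM of nucleophile. I left these notes for the next person at the bench.

common to all: electrophile 38 mM

|  | nucleophile | remark | time |
|---|---|---|---|
| ochre | 32 mM | run made earlier |  |
| blue | 38 mM | run made earlier |  |
| east | 61.0 mM |  | 4.0 min |
| south | 36.0 mM |  | 4.0 min |
| west | 47.0 mM |  | 4.0 min |

- ochre (time / min: electrophile / %, product / %): 0.250: 83.3, 16.9; 0.333: 80.1, 20.4; 0.667: 72.1, 27.9; 1.00: 68.9, 31.3; 1.50: 65.8, 33.6; 3.00: 63.9, 36.4
- blue (time / min: electrophile / %, product / %): 0.500: 71.1, 28.4; 1.00: 64.0, 36.2; 1.33: 62.0, 37.9; 2.00: 59.0, 40.2; 2.50: 59.5, 41.0; 3.00: 58.6, 40.8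

(each reading ± 0.3 percentage points)

- a reading or a percentage of product counts all its forms, free or not

- part of the electrophile that has reacted at the end, east
- part of the electrophile that has reacted at the end, south
- part of the electrophile that has reacted at the end, west
- what raising the concentration of nucleophile from its lowest to its highest value here does to the part of the electrophile that has reacted (changes below 5 percentage points count as none) (no change / it rises / it falls)

2. Blue's readings gave 0.408 as the stall share, the last c(product) read over the charged c(nucleophile). Ochre gave 0.432, a higher reading.

3. Blue's product moved from 40.2 % at 2.00 min to 40.8 % at 3.00 min, so I expected the new flasks to stand nearly still by 4.0 min. I wrote: add nothing and don't wait longer.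

4. Blue's share gave me 65.5 % reacted in east, 38.7 % in south and 50.5 % in west, so the part reacted rises. The share had fallen from ochre to blue, so I warned that east might land lower.

5. The forecast said “Both runs level off”. It gave 55.6 % for east, 39.7 % for south and 47.6 % for west, with the trend it rises. My east was higher, and my south was lower.

6. The flasks gave 59.0 % in east, 40.1 % in south and 49.2 % in west, so from south to east the part reacted moved by 19 percentage points: it rises. The forecast held within its margins.

    nucleophile + acid set free ⇌ protonated nucleophile, settled at all times (K = 57000 L mol⁻¹)
    crystals ⇌ product, rate k2*(cs2 - [product]) while solid is left; crystals form when [product] > cs2 (solubility = 14.0 mM, k = 2.50 s⁻¹)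
    2 nucleophile → homo dimer (k = 0.208 L mol⁻¹ s⁻¹)
    electrophile + nucleophile ⇌ acid set free + product (K = 3.00, k = 0.545 L mol⁻¹ s⁻¹)

7. East's stall share came to 0.367, below blue's, so my east stood 6.5 points too high. Nucleophile was the limiting reagent in east: 0.96 % of its charge stayed free, against 41 % of the electrophile. The neighbour flask, like east but with 65 mM of electrophile, reckons with blue's share to 38.3 % reacted. It ended at 40.2 %, with 0.44 % of its nucleophile free.

All runs are simulated for an exercise.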